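**Plan**

Numbering: lactone O1, C2 (C=O), C3 (exocyclic CH2), C4 (CO2H), C5 (side chain C1'–C15', carbinol C14'). The target is 4S,5S,14'S, with C4 and C5 cis.
Enabling feature: the C4–C5 bond joins the two ring stereocentres, and C4 is attached to an intact 2-carboxyallyl unit (CH2=C3–C2). The five-membered ring is therefore the retron of an aldehyde allylboration followed by lactonisation.
Cuts: first the C4 methyl ester and the C14' silyl ether, then O1–C2 and C4–C5 in one operation. This leaves a C16 silyloxy aldehyde and a 2-(borylmethyl)fumarate.
Forward order: pentadecanolide plus one methyl carbon gives the chain, and dimethyl itaconate gives the boronate. Their union makes C4–C5, the only ring closes in the same flask, and aqueous acid then frees the acid and the alcohol.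
Stereochemistry: C14' comes from an enzymatic ketone reduction and C5 from the chiral phosphoric acid (Re face of the aldehyde). C4 comes from the alkene geometry of the boronate, relayed through a chair transition state.

Key step: step 8

Assumption: the facial sense of (R)-TRIP (Re face of RCHO) is carried over from allyl and crotyl pinacolboronates; it would be checked on a model aldehyde, and the antipodal acid taken if the sense proves opposite.

**Route**

Step 1
Reactants: 1 pentadecanolide (oxacyclohexadecan-2-one)
Product: 2 15-hydroxy-N-methoxy-N-methylpentadecanamide
Conditions: MeNH(OMe)·HCl, iPrMgCl, THF, −20 to 0 °C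
Reagents that add atoms: N,O-dimethylhydroxylamine hydrochloride, Cl.CNOC
Why: Aminolysis of the macrolactone by the chloromagnesium amide of N,O-dimethylhydroxylamine (Weinreb amide formation from an ester) is driven by the strong nitrogen nucleophile and frees the terminal alcohol, which needs no protection for the next step.

Step 2
Reactants: 2 15-hydroxy-N-methoxy-N-methylpentadecanamide
Product: 3 16-hydroxyhexadecan-2-one
Conditions: MeMgBr (3 equiv), THF, 0 °C; aq. NH4Cl
Reagents that add atoms: methylmagnesium bromide, C[Mg]Br
Why: In this Weinreb ketone synthesis the first equivalent of Grignard reagent deprotonates the alcohol and the next adds once to the amide, whose magnesium chelate holds until the quench so that no tertiary alcohol can form.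

Step 3
Reactants: 3 16-hydroxyhexadecan-2-one
Product: 4 (15S)-hexadecane-1,15-diol
Conditions: ADH-A (alcohol dehydrogenase from Rhodococcus ruber), NAD+ (cat.), iPrOH/phosphate buffer pH 7.5, 30 °C
Reagents that add atoms: none
Why: In this biocatalytic asymmetric ketone reduction with isopropanol as coupled hydrogen donor the enzyme passes hydride from NADH to the Re face of methyl ketones, which sets 15S, and it tells methyl from a long unbranched chain better than chemical catalysts do while leaving primary alcohols alone.

Step 4
Reactants: 4 (15S)-hexadecane-1,15-diol
Product: 5 (15S)-15-hydroxyhexadecanal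
Conditions: TEMPO (10 mol %), PhI(OAc)2 (1.1 equiv), CH2Cl2, rt
Reagents that add atoms: none
Why: Under Piancatelli–Margarita oxidation conditions the hindered oxoammonium ion reacts much faster with the primary than with the secondary alcohol and, without water, stops at the aldehyde, so the two hydroxyl groups are told apart without extra protecting-group steps.

Step 5
Reactants: 5 (15S)-15-hydroxyhexadecanal
Product: 6 (15S)-15-(tert-butyldimethylsilyloxy)hexadecanal
Conditions: TBSCl, imidazole, DMF, rt
Reagents that add atoms: tert-butyldimethylsilyl chloride, CC(C)(C)[Si](C)(C)Cl
Why: Imidazole-promoted silylation of a secondary alcohol leaves the aldehyde untouched and does not affect the C–O bond at C15.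

Step 6
Reactants: 7 dimethyl itaconate
Product: 9 dimethyl (2Z)-2-(bromomethyl)but-2-enedioate (dimethyl 2-(bromomethyl)fumarate; esters trans; CH2Br cis to the C4 ester), via racemic dibromide 8 (not isolated)
Conditions: Br2 (1.0 equiv), CH2Cl2, reflux; then Et3N (1.05 equiv), 0 °C to rt
Reagents that add atoms: bromine, BrBr
Why: Electrophilic bromine addition to the 1,1-disubstituted alkene followed by amine-induced dehydrobromination (E1cB-like loss of the acidic proton next to the ester and of the tertiary bromide) gives the conjugated diester, for which the more stable arrangement with the two esters trans is expected.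

Step 7
Reactants: 9 dimethyl (2Z)-2-(bromomethyl)but-2-enedioate; 10 bis(pinacolato)diboron
Product: 11 dimethyl (2E)-2-[(4,4,5,5-tetramethyl-1,3,2-dioxaborolan-2-yl)methyl]but-2-enedioate (esters trans; CH2B cis to the C4 ester)
Conditions: Pd2(dba)3 (2.5 mol %), toluene, 50 °C; short silica plug, used promptly
Reagents that add atoms: none
Why: In this Miyaura-type borylation of an allylic halide zerovalent palladium inserts into the C–Br bond, the allyl complex transmetalates with the diboron reagent and reductive elimination at the unsubstituted CH2 terminus gives the primary boronate, the trans-diester geometry being both the starting and the thermodynamically preferred one.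

Step 8
Reactants: 6 (15S)-15-(tert-butyldimethylsilyloxy)hexadecanal; 11 dimethyl (2E)-2-[(pinacolboryl)methyl]but-2-enedioate (1.3 equiv)
Product: 13 methyl (2S,3S)-2-[(14S)-14-(tert-butyldimethylsilyloxy)pentadecyl]-4-methylidene-5-oxooxolane-3-carboxylate (cis lactone), via open-chain syn borate 12 (not isolated)
Conditions: (R)-TRIP [(R)-3,3'-bis(2,4,6-triisopropylphenyl)-1,1'-binaphthyl-2,2'-diyl hydrogen phosphate] (10 mol %), 4 Å MS, toluene, 0 °C to rt, then 40 °C
Reagents that add atoms: none
Why: Proposed new method: the phosphoric acid proton binds a pinacol oxygen of 11 and so raises the Lewis acidity of boron, the aldehyde oxygen of 6 coordinates, and the allyl unit is transferred through a closed six-membered chair in which the ester-bearing alkene carbon (future C4) bonds to the formyl carbon (C5) while the CH2–B carbon becomes the exocyclic methylene, giving borate 12. The closest known reaction types are the TRIP-catalysed allyl- and crotylboration of aldehydes with pinacol boronates and the acid-catalysed stereospecific allylboration–lactonisation of 2-(alkoxycarbonyl)allylboronates; not yet shown is their combination on a boronate that carries a second ester on the transferring carbon and is therefore a poor nucleophile, which at least should keep the uncatalysed racemic pathway negligible. The lactone ring closes by 5-exo-trig acyl substitution of the B–O oxygen of 12 on the C2 methyl ester with loss of MeOBpin, whereas attack on the C4 ester would give a four-membered ring and does not compete. C5 is set by the catalyst, whose binaphthyl pocket is expected to expose the Re face of the unbranched aldehyde (5S), and C4 is set relative to C5 by the alkene geometry, because the ester lying cis to CH2B must sit axial while the alkyl chain sits equatorial, which gives the syn adduct and hence only the cis lactone (4S). The step needs γ-regioselectivity, syn diastereoselectivity and enantioface selectivity: the first two follow from the cyclic transition state and the defined E alkene of 11, and the third rests on the catalyst alone because C14' is too remote to matter. No base is present, so the acidic C4–H next to the new methylene is left undisturbed.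

Step 9
Reactants: 13 methyl (2S,3S)-2-[(14S)-14-(tert-butyldimethylsilyloxy)pentadecyl]-4-methylidene-5-oxooxolane-3-carboxylate
Product: 15 (2S,3S)-2-[(14S)-14-hydroxypentadecyl]-4-methylidene-5-oxooxolane-3-carboxylic acid (target), via hydroxy methyl ester 14 (not isolated)
Conditions: 6 M aq. HCl, butanone, reflux
Reagents that add atoms: water, O
Why: Acid-catalysed silyl ether cleavage and ester hydrolysis under the conditions established for methyl esters of α-methylene paraconic acids involve no base, so C4 is not deprotonated, and any lactone that opens can only re-close to the same five-membered ring with retention at C5.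

**Compound list**

1 | pentadecanolide (oxacyclohexadecan-2-one) | O=C1CCCCCCCCCCCCCCO1 | starting material
2 | 15-hydroxy-N-methoxy-N-methylpentadecanamide | CON(C)C(=O)CCCCCCCCCCCCCCO | intermediate
3 | 16-hydroxyhexadecan-2-one | CC(=O)CCCCCCCCCCCCCCO | intermediate
4 | (15S)-hexadecane-1,15-diol | OCCCCCCCCCCCCCC[C@H](C)O | intermediate
5 | (15S)-15-hydroxyhexadecanal | O=CCCCCCCCCCCCCC[C@H](C)O | intermediate
6 | (15S)-15-(tert-butyldimethylsilyloxy)hexadecanal | O=CCCCCCCCCCCCCC[C@H](C)O[Si](C)(C)C(C)(C)C | intermediate
7 | dimethyl itaconate | C=C(CC(=O)OC)C(=O)OC | starting material
8 | dimethyl 2-bromo-2-(bromomethyl)butanedioate (racemic, not isolated) | COC(=O)CC(Br)(CBr)C(=O)OC | intermediate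
9 | dimethyl (2Z)-2-(bromomethyl)but-2-enedioate | COC(=O)/C=C(\CBr)C(=O)OC | intermediate
10 | bis(pinacolato)diboron | CC1(C)OB(OC1(C)C)B1OC(C)(C)C(C)(C)O1 | starting material
11 | dimethyl (2E)-2-[(4,4,5,5-tetramethyl-1,3,2-dioxaborolan-2-yl)methyl]but-2-enedioate | COC(=O)/C=C(\CB1OC(C)(C)C(C)(C)O1)C(=O)OC | intermediate
12 | dimethyl (2S)-2-[(1S,15S)-15-(tert-butyldimethylsilyloxy)-1-(4,4,5,5-tetramethyl-1,3,2-dioxaborolan-2-yloxy)hexadecyl]-3-methylidenebutanedioate (not isolated) | C=C(C(=O)OC)[C@H](C(=O)OC)[C@@H](OB1OC(C)(C)C(C)(C)O1)CCCCCCCCCCCCC[C@H](C)O[Si](C)(C)C(C)(C)C | intermediate
13 | methyl (2S,3S)-2-[(14S)-14-(tert-butyldimethylsilyloxy)pentadecyl]-4-methylidene-5-oxooxolane-3-carboxylate | C=C1C(=O)O[C@@H](CCCCCCCCCCCCC[C@H](C)O[Si](C)(C)C(C)(C)C)[C@H]1C(=O)OC | intermediate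
14 | methyl (2S,3S)-2-[(14S)-14-hydroxypentadecyl]-4-methylidene-5-oxooxolane-3-carboxylate (not isolated) | C=C1C(=O)O[C@@H](CCCCCCCCCCCCC[C@H](C)O)[C@H]1C(=O)OC | intermediate
15 | (2S,3S)-2-[(14S)-14-hydroxypentadecyl]-4-methylidene-5-oxooxolane-3-carboxylic acid | C=C1C(=O)O[C@@H](CCCCCCCCCCCCC[C@H](C)O)[C@H]1C(=O)O | target

**Step count and risks**

Total step count: 9. Longest linear sequence: 7 (steps 1–5, 8, 9).

Steps most likely to fail:

1. Step 8 (new method).
- Risk: allyl transfer from the doubly ester-deactivated boronate may be too slow for an acid of moderate strength.
- Risk: facial discrimination on an unbranched aliphatic aldehyde may be incomplete. The resulting ring epimers differ from the wanted compound only in their relation to the remote C14' and would be hard to remove.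
- Fallback: a chiral auxiliary on boron is combined with a strong achiral Lewis acid, both known for 2-(alkoxycarbonyl)allylboronates. It sets out from boronate 11 and aldehyde 6 and returns at lactone 13.
- Aqueous KHF2 in methanol should turn 11 into potassium [(2E)-2,3-bis(methoxycarbonyl)prop-2-en-1-yl]trifluoroborate F1. TMSCl and the known camphor-derived auxiliary 2-phenylbornane-2,3-diol (exo,exo diol, using the enantiomer that gives 13) in MeCN should convert it into the chiral cyclic boronate F2.
- F2 and 6 under Sc(OTf)3 (10 mol %) in CH2Cl2, from −78 °C upward, should pass through the same chair to the open-chain bornanediol borate F3, which lactonises to 13 on warming.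
- The alkene geometry still fixes the cis relation, and the diol now fixes the face. A trial would show which camphor series furnishes the drawn lactone configuration.

2. Step 7.
- Risk: syn/anti equilibration of the allylpalladium intermediate could erode the alkene geometry on which the cis relation depends.
- Risk: allyl–allyl coupling could consume the bromide, and the vinylogous α-boryl ester could lose boron on silica.
- Fallback: copper-mediated SN2' borylation of a Baylis–Hillman acetate, known to give 3-substituted 2-(alkoxycarbonyl)allylboronates with the substituent cis to CH2B. It sets out from bis(pinacolato)diboron 10, takes methyl acrylate and methyl glyoxylate as further commercial inputs, and returns at boronate 11.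
- DABCO should join the two esters to racemic dimethyl 2-hydroxy-3-methylidenebutanedioate F4. Ac2O/pyridine should give racemic dimethyl 2-acetoxy-3-methylidenebutanedioate F5.
- CuCl, LiCl, KOAc and 10 in DMF at rt should then add boron to the CH2 terminus with loss of acetate. No allylpalladium species is involved, and the geometry is set in the elimination.

3. Step 9.
- Risk: acid-catalysed enolisation at C4 in the hot medium could cause cis-to-trans epimerisation or migration of the alkene into the ring.
- Fallback: two neutral or cold operations instead of one hot acidic one. It sets out from 13 and returns at 15.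
- Aqueous HF in MeCN at 0 °C should remove the silyl group, and hydroxy methyl ester 14 is this time isolated.
- Pig liver esterase in pH 7 phosphate buffer with a little acetone at rt should then hydrolyse the methyl ester, as is done for acid- and base-labile prostaglandin methyl esters. No compound outside the list is made.

**Further compounds**

F1 | step 8 | potassium [(2E)-2,3-bis(methoxycarbonyl)prop-2-en-1-yl]trifluoroborate | COC(=O)/C=C(\C[B-](F)(F)F)C(=O)OC.[K+]
F2 | step 8 | 2-phenylbornane-2,3-diyl [(2E)-2,3-bis(methoxycarbonyl)prop-2-en-1-yl]boronate (from one enantiomer of the exo,exo diol; bornanediol stereocentres left unspecified in the SMILES of F2 and F3) | CC12CCC(C1(C)C)C3OB(C/C(C(=O)OC)=C\C(=O)OC)OC23c4ccccc4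
F3 | step 8 | open-chain syn borate, analogue of 12 carrying the 2-phenylbornane-2,3-diol on boron (not isolated) | CC12CCC(C1(C)C)C3OB(O[C@@H](CCCCCCCCCCCCC[C@H](C)O[Si](C)(C)C(C)(C)C)[C@@H](C(=O)OC)C(=C)C(=O)OC)OC23c4ccccc4
F4 | step 7 | dimethyl 2-hydroxy-3-methylidenebutanedioate (racemic) | C=C(C(=O)OC)C(O)C(=O)OC
F5 | step 7 | dimethyl 2-acetoxy-3-methylidenebutanedioate (racemic) | C=C(C(=O)OC)C(OC(C)=O)C(=O)OC
F0 | step 9 | none | none
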